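A small charge of L, 0.039 M in the east run, stalls with D at 47.0% after 6.00 d. The larger 0.058 M of the south-east flask shows 47.7% at 6.00 d. That stall is what to watch.

| setting | south-east | east | flask |
|---|---|---|---|
| L | 0.058 M | 0.039 M | 0.058 M |
| J | 1.3 equiv | 1.3 equiv | 1.30 equiv |
| X | 20 mol% | 20 mol% | 20 mol% |
| remark | the very flask that is asked about, followed so far | run made earlier |  |
| time |  |  | 15 d |
| volume of the second phase over the first |  |  | 1.0 |

| run | time / d | L / % | D / % |
|---|---|---|---|
| south-east | 0.500 | 72.2 | 27.2 |
| south-east | 1.67 | 55.2 | 44.8 |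
| south-east | 3.00 | 53.9 | 47.5 |
| south-east | 4.00 | 53.1 | 46.9 |
| south-east | 6.00 | 52.8 | 47.7 |
| east | 0.833 | 70.5 | 29.3 |
| east | 1.67 | 59.6 | 41.0 |
| east | 3.00 | 53.7 | 46.6 |
| east | 6.00 | 53.0 | 47.0 |
| east | 10.0 | 53.7 | 47.8 |

(scatter of a reading: 0.5 percentage points)

- charges count per volume of the first phase; a concentration in a rate is the amount of a species over the volume of its own phase; every rate counts per litre of the first phase
- the numbers in the tables scatter with a standard deviation of 0.5 percentage points
- the earlier runs hold the two phases in the same ratio of volumes as the flask asked about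

- share of the L used up at 15 d
- D at 15 d, in percent of the L charged

1. Ceiling. If one J serves one L, then 1.3 equiv of J makes L the limiting reagent. The charge then allows D up to 100% of the L charged.

2. Floor. The south-east flask shows 47.7% of D at 6.00 d. That single reading carries a scatter of 0.5 percentage points, so I pool it with others.

3. Tightening. I use the stall ratio, the late [D] over the late [L], pooled over 4.00 d and 6.00 d south-east and 6.00 d and 10.0 d east: 0.891.

4. Drift. In the east run, L reads 53.0% at 6.00 d and 53.7% at 10.0 d, so I see no fall. I assume the ratio holds to 15 d.

5. My bracket. The readings from 3.00 d onward give a share D/(D+L) of 46.5% at the low end, east at 3.00 d, and 47.5% at the high end, south-east at 6.00 d. The pooled ratio gives me 47.1%.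

6. The forecast. It says 47% used up and 47% of D, inside my bracket. Its ground: “The flask is simply the south-east run continued”.

7. The result. The flask gives 47.3% used up and 47.3% of D, above 46.5% and below 47.5%.

    X + J ⇌ G + Q (K = 0.720, k = 0.00140 M⁻¹ s⁻¹)
    L + G ⇌ D + X (K = 0.970, k = 0.00210 M⁻¹ s⁻¹)

8. Over the second half of the time, the shares in this flask move by 0 points. Its final [D]/[L] is 0.897, beside my 0.891. For a neighbour with 0.23 M of L, at the same equivalents and loading, 0.891 gives a share of 47.1%. That neighbour ends with D at 47.3%.

(The runs are calculated with constants of no real substance; noise was put on by code.)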